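The aroyl carbonyl, the C4 methine and the tertiary C3 carbinol of the butyrolactone ring form a β-hydroxy ketone whose oxygen and acyl group are cis, i.e. an opened 4,5-dihydroisoxazole. Everything rests on cutting the C4–C(=O) bond. The nitrile oxide of O-benzylvanillin and a (Z)-2-arylmethyl-2-butene-1,4-diol mono-silyl ether are joined by a zinc tartrate-directed enantioselective 1,3-dipolar cycloaddition. In one operation it makes the C4–acyl carbon bond and the C3–O bond on one alkene face, setting both stereocentres and the full carbon skeleton. The precursor is an achiral trisubstituted allylic alcohol. Oxidation–lactonisation, N–O hydrogenolysis and debenzylation finish the synthesis.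

Key step: step 7

Assumption: the zinc tartrate system is taken to respond to 7 in the same facial sense as to unsubstituted allyl alcohol, where the (R,R)-tartrate leads to (5R)-5-(hydroxymethyl)isoxazolines. The (S,S)-tartrate is therefore chosen for the (5S) product, and the enantiomeric tartrate would be used if the sense proved opposite.

Step 1
Reactants: 1 4-(benzyloxy)-3-methoxybenzyl alcohol
Product: 2 4-(benzyloxy)-3-methoxybenzyl bromide
Conditions: PBr3 (0.4 equiv), Et2O, 0 °C; used without storage
Reagents that add atoms: phosphorus tribromide, BrP(Br)Br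
Why: Substitution of an activated phosphite ester by bromide (alcohol-to-bromide conversion with PBr3) is fast on this electron-rich benzylic alcohol and leaves the aryl benzyl ether intact.

Step 2
Reactants: 2 4-(benzyloxy)-3-methoxybenzyl bromide; 3 ethyl 2-[bis(2-methylphenoxy)phosphoryl]acetate
Product: 4 ethyl 3-[4-(benzyloxy)-3-methoxyphenyl]-2-[bis(2-methylphenoxy)phosphoryl]propanoate (racemic)
Conditions: NaH, THF/DMF, 0 °C to rt, slight excess of 3
Reagents that add atoms: none
Why: SN2 C-alkylation of the stabilised phosphonoacetate carbanion with a reactive benzylic bromide, the excess of 3 limiting double alkylation; the new stereocentre is lost in step 3.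

Step 3
Reactants: 4 ethyl 3-[4-(benzyloxy)-3-methoxyphenyl]-2-[bis(2-methylphenoxy)phosphoryl]propanoate; 5 (tert-butyldimethylsilyloxy)acetaldehyde
Product: 6 ethyl (Z)-2-[4-(benzyloxy)-3-methoxybenzyl]-4-(tert-butyldimethylsilyloxy)but-2-enoate
Conditions: NaH, THF, −78 to 0 °C
Reagents that add atoms: none
Why: In this Z-selective Horner–Wadsworth–Emmons olefination the electron-poor diaryl phosphonate makes elimination from the kinetic adduct fast, so ester and CH2OTBS should end up cis.

Step 4
Reactants: 6 ethyl (Z)-2-[4-(benzyloxy)-3-methoxybenzyl]-4-(tert-butyldimethylsilyloxy)but-2-enoate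
Product: 7 (Z)-2-[4-(benzyloxy)-3-methoxybenzyl]-4-(tert-butyldimethylsilyloxy)but-2-en-1-ol
Conditions: i-Bu2AlH (2.5 equiv), CH2Cl2, −78 °C; aq. potassium sodium tartrate work-up
Reagents that add atoms: none
Why: 1,2-Reduction of the enoate with i-Bu2AlH gives the allylic alcohol with retention of the Z geometry, and the cold aluminium alkoxide should not trigger silyl migration.

Step 5
Reactants: 8 4-(benzyloxy)-3-methoxybenzaldehyde (O-benzylvanillin)
Product: 9 (E)-4-(benzyloxy)-3-methoxybenzaldehyde oxime
Conditions: NH2OH·HCl, NaOAc, EtOH/H2O, rt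
Reagents that add atoms: hydroxylamine hydrochloride, Cl.NO
Why: Oxime condensation of an aromatic aldehyde under acetate buffer is a reliable carbonyl–amine condensation.

Step 6
Reactants: 9 (E)-4-(benzyloxy)-3-methoxybenzaldehyde oxime
Product: 10 (Z)-4-(benzyloxy)-N-hydroxy-3-methoxybenzimidoyl chloride
Conditions: NCS (1.0 equiv), DMF, rt
Reagents that add atoms: N-chlorosuccinimide, O=C1CCC(=O)N1Cl
Why: Chlorination of the aldoxime CH with NCS in DMF (hydroximoyl chloride synthesis) is faster than ring chlorination when one equivalent is used.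

Step 7
Reactants: 7 (Z)-2-[4-(benzyloxy)-3-methoxybenzyl]-4-(tert-butyldimethylsilyloxy)but-2-en-1-ol; 10 (Z)-4-(benzyloxy)-N-hydroxy-3-methoxybenzimidoyl chloride
Product: 12 [(4S,5S)-5-[4-(benzyloxy)-3-methoxybenzyl]-3-[4-(benzyloxy)-3-methoxyphenyl]-4-[(tert-butyldimethylsilyloxy)methyl]-4,5-dihydroisoxazol-5-yl]methanol, via nitrile oxide 11 (not isolated)
Conditions: 7, Et2Zn (1 equiv), CHCl3, 0 °C; (S,S)-diisopropyl tartrate (1 equiv); Et2Zn (1 equiv); 1,4-dioxane; 10 added slowly, 0 °C to rt
Reagents that add atoms: none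
Why: The first Et2Zn turns 7 into its ethylzinc alkoxide, the tartrate and the second Et2Zn build a dinuclear zinc tartrate that also binds 10 as its O-zinc salt, chloride loss releases nitrile oxide 11 still held through its oxygen, and a concerted suprafacial [3+2] cycloaddition inside this assembly forms the aryl-C(=N)–C4 bond and the O–C5 bond together. The closest known reaction type is the diisopropyl tartrate/zinc-mediated asymmetric 1,3-dipolar cycloaddition of nitrile oxides to allylic alcohols, the chiral version of the magnesium alkoxide-directed nitrile oxide cycloaddition. The only ring closed is the five-membered 4,5-dihydroisoxazole, made by intermolecular concerted cycloaddition of the C–N–O dipole across the C=C bond, both ring bonds forming in one step. The quaternary C5 is controlled by the (S,S)-tartrate, which leaves one face of the zinc-bound alkene open to the held dipole, and C4 follows from stereospecific syn addition to the Z alkene, so CH2OH and CH2OTBS stay cis and the ring oxygen and the aryl-bearing carbon sit on the same face. The step needs regioselectivity (oxygen to the fully substituted alkene carbon, carbon terminus to the CH end), secured both by delivery of the dipole oxygen from the zinc on the neighbouring CH2O group and by the steric preference of trisubstituted alkenes, while the silyl cap on the other allylic oxygen switches off the competing direction. Dimerisation of 11 to the furoxan is held back by slow addition of 10 and by the rate gain of the templated pathway.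

Step 8
Reactants: 12 [(4S,5S)-5-[4-(benzyloxy)-3-methoxybenzyl]-3-[4-(benzyloxy)-3-methoxyphenyl]-4-[(tert-butyldimethylsilyloxy)methyl]-4,5-dihydroisoxazol-5-yl]methanol
Product: 16 (3aS,6aS)-6a-[4-(benzyloxy)-3-methoxybenzyl]-3-[4-(benzyloxy)-3-methoxyphenyl]-3a,4-dihydrofuro[3,4-d]isoxazol-6(6aH)-one, via aldehyde 13 (not isolated), via silyloxy acid 14 (not isolated), via hydroxy acid 15 (not isolated)
Conditions: TEMPO (cat.), PhI(OAc)2 (2.5 equiv), MeCN/H2O, rt; extractive work-up; crude acid, 2 M HCl, THF, rt
Reagents that add atoms: water, O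
Why: Oxoammonium (TEMPO/PhI(OAc)2) oxidation takes the only free primary alcohol through aldehyde 13 and its hydrate to acid 14, and acidic desilylation then frees the cis-disposed CH2OH, which closes the cis-fused γ-lactone by 5-exo-trig acyl substitution without touching either stereocentre.

Step 9
Reactants: 16 (3aS,6aS)-6a-[4-(benzyloxy)-3-methoxybenzyl]-3-[4-(benzyloxy)-3-methoxyphenyl]-3a,4-dihydrofuro[3,4-d]isoxazol-6(6aH)-one
Product: 18 (3S,4S)-4-[4-(benzyloxy)-3-methoxybenzoyl]-3-[4-(benzyloxy)-3-methoxybenzyl]-3-hydroxydihydrofuran-2(3H)-one, via hydroxy ketimine 17 (not isolated)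
Conditions: H2 (1 atm), Raney Ni, B(OH)3, MeOH/THF/H2O, rt
Reagents that add atoms: water, O
Why: Hydrogenolysis of the weak N–O bond gives ketimine 17, which the boric acid buffer should hydrolyse faster than it is reduced (reductive isoxazoline-to-aldol unmasking), the near-neutral medium guarding against epimerisation, dehydration and retro-aldol cleavage; any early loss of a benzyl group converges in step 10.

Step 10
Reactants: 18 (3S,4S)-4-[4-(benzyloxy)-3-methoxybenzoyl]-3-[4-(benzyloxy)-3-methoxybenzyl]-3-hydroxydihydrofuran-2(3H)-one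
Product: 19 (3S,4S)-3-hydroxy-4-(4-hydroxy-3-methoxybenzoyl)-3-(4-hydroxy-3-methoxybenzyl)dihydrofuran-2(3H)-one (target)
Conditions: H2 (1 atm), Pd/C, EtOAc, rt, stopped at full debenzylation
Reagents that add atoms: none
Why: Catalytic hydrogenolysis of the two aryl benzyl ethers under neutral conditions should spare the electron-rich aryl ketone, the lactone and both stereocentres.

Compound list
1 | 4-(benzyloxy)-3-methoxybenzyl alcohol | OCc1ccc(OCc2ccccc2)c(OC)c1 | starting material
2 | 4-(benzyloxy)-3-methoxybenzyl bromide | BrCc1ccc(OCc2ccccc2)c(OC)c1 | intermediate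
3 | ethyl 2-[bis(2-methylphenoxy)phosphoryl]acetate | CCOC(=O)CP(=O)(Oc1ccccc1C)Oc1ccccc1C | starting material
4 | ethyl 3-[4-(benzyloxy)-3-methoxyphenyl]-2-[bis(2-methylphenoxy)phosphoryl]propanoate (racemic) | CCOC(=O)C(Cc1ccc(OCc2ccccc2)c(OC)c1)P(=O)(Oc1ccccc1C)Oc1ccccc1C | intermediate
5 | (tert-butyldimethylsilyloxy)acetaldehyde | O=CCO[Si](C)(C)C(C)(C)C | starting material
6 | ethyl (Z)-2-[4-(benzyloxy)-3-methoxybenzyl]-4-(tert-butyldimethylsilyloxy)but-2-enoate | CCOC(=O)/C(Cc1ccc(OCc2ccccc2)c(OC)c1)=C\CO[Si](C)(C)C(C)(C)C | intermediate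
7 | (Z)-2-[4-(benzyloxy)-3-methoxybenzyl]-4-(tert-butyldimethylsilyloxy)but-2-en-1-ol | OC/C(Cc1ccc(OCc2ccccc2)c(OC)c1)=C\CO[Si](C)(C)C(C)(C)C | intermediate
8 | 4-(benzyloxy)-3-methoxybenzaldehyde | COc1cc(C=O)ccc1OCc1ccccc1 | starting material
9 | (E)-4-(benzyloxy)-3-methoxybenzaldehyde oxime | COc1cc(/C=N/O)ccc1OCc1ccccc1 | intermediate
10 | (Z)-4-(benzyloxy)-N-hydroxy-3-methoxybenzimidoyl chloride | COc1cc(/C(Cl)=N/O)ccc1OCc1ccccc1 | intermediate
11 | 4-(benzyloxy)-3-methoxybenzonitrile oxide | COc1cc(C#[N+][O-])ccc1OCc1ccccc1 | intermediate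
12 | [(4S,5S)-5-[4-(benzyloxy)-3-methoxybenzyl]-3-[4-(benzyloxy)-3-methoxyphenyl]-4-[(tert-butyldimethylsilyloxy)methyl]-4,5-dihydroisoxazol-5-yl]methanol | COc1cc(C[C@]2(CO)ON=C(c3ccc(OCc4ccccc4)c(OC)c3)[C@H]2CO[Si](C)(C)C(C)(C)C)ccc1OCc1ccccc1 | intermediate
13 | (4S,5S)-5-carbaldehyde corresponding to 12 | COc1cc(C[C@]2(C=O)ON=C(c3ccc(OCc4ccccc4)c(OC)c3)[C@H]2CO[Si](C)(C)C(C)(C)C)ccc1OCc1ccccc1 | intermediate
14 | (4S,5S)-5-carboxylic acid corresponding to 12 (silyl ether intact) | COc1cc(C[C@]2(C(=O)O)ON=C(c3ccc(OCc4ccccc4)c(OC)c3)[C@H]2CO[Si](C)(C)C(C)(C)C)ccc1OCc1ccccc1 | intermediate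
15 | (4S,5S)-4-(hydroxymethyl)-4,5-dihydroisoxazole-5-carboxylic acid (desilylated 14) | COc1cc(C[C@]2(C(=O)O)ON=C(c3ccc(OCc4ccccc4)c(OC)c3)[C@H]2CO)ccc1OCc1ccccc1 | intermediate
16 | (3aS,6aS)-6a-[4-(benzyloxy)-3-methoxybenzyl]-3-[4-(benzyloxy)-3-methoxyphenyl]-3a,4-dihydrofuro[3,4-d]isoxazol-6(6aH)-one | COc1cc(C[C@]23ON=C(c4ccc(OCc5ccccc5)c(OC)c4)[C@H]2COC3=O)ccc1OCc1ccccc1 | intermediate
17 | N–H ketimine of 18 (cis 3-hydroxy-4-carboximidoyl lactone) | COc1cc(C[C@@]2(O)C(=O)OC[C@@H]2C(=N)c2ccc(OCc3ccccc3)c(OC)c2)ccc1OCc1ccccc1 | intermediate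
18 | (3S,4S)-4-[4-(benzyloxy)-3-methoxybenzoyl]-3-[4-(benzyloxy)-3-methoxybenzyl]-3-hydroxydihydrofuran-2(3H)-one | COc1cc(C[C@@]2(O)C(=O)OC[C@@H]2C(=O)c2ccc(OCc3ccccc3)c(OC)c2)ccc1OCc1ccccc1 | intermediate
19 | (3S,4S)-3-hydroxy-4-(4-hydroxy-3-methoxybenzoyl)-3-(4-hydroxy-3-methoxybenzyl)dihydrofuran-2(3H)-one | COc1cc(C[C@@]2(O)C(=O)OC[C@@H]2C(=O)c2ccc(O)c(OC)c2)ccc1O | target

Total step count: 10. Longest linear sequence: 8 (steps 1–4 and 7–10).

Steps most likely to fail

Step 7. The tartrate may discriminate the faces of a trisubstituted Z alkene only weakly. The cycloaddition may also be so slow that the nitrile oxide dimerises. The fallback sets out from 7 and 10 and comes back at 12.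
- The bromomagnesium alkoxide of 7 (EtMgBr, CH2Cl2, 0 °C) is treated with 10.
- This achiral, strongly accelerated magnesium alkoxide-directed cycloaddition should give the racemic isoxazoline alcohol F1 with the same regiochemistry and relative configuration.
- Esterification with (S)-O-methylmandelic acid (EDC, DMAP, CH2Cl2) and separation of the two diastereomeric esters by chromatography or crystallisation gives the (4S,5S)-configured mandelate ester F2.
- LiOH in THF/H2O releases 12.

Step 9. The ketimine may be over-reduced before it hydrolyses. The freed β-hydroxy ketone may also lose water or undergo retro-aldol cleavage on the strained bicycle. The fallback changes both the order of events and the reductant class; it sets out from 12 and comes back at 18.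
- The N–O bond of 12 is cleaved without hydrogen (Mo(CO)6, MeCN/H2O, reflux) to the open-chain keto diol F3.
- The primary alcohol of F3 is oxidised under buffered conditions (TEMPO, NaClO2, cat. NaOCl, pH 7 buffer, MeCN) to the keto hydroxy acid F4.
- 2 M HCl in THF removes the silyl group, and lactonisation gives 18.

Step 8. Oxidation of the neopentyl-type alcohol may be sluggish. The silyl group may then be lost early, with oxidation at the wrong carbinol. The fallback reaches the lactone through a lactol instead of an acid; it sets out from 12 and comes back at 16.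
- Dess–Martin periodinane (CH2Cl2, NaHCO3) gives aldehyde 13, now isolated.
- HF·pyridine in THF removes the silyl group and the hydroxy aldehyde closes to the fused lactol F5.
- Ag2CO3 on Celite (toluene, reflux) oxidises F5 to 16.

Further compounds
F1 | step 7 | racemic isoxazoline alcohol, relative configuration (4S*,5S*), constitution of 12 | COc1cc(CC2(CO)ON=C(c3ccc(OCc4ccccc4)c(OC)c3)C2CO[Si](C)(C)C(C)(C)C)ccc1OCc1ccccc1
F2 | step 7 | (S)-O-methylmandelate ester of 12 | COc1cc(C[C@]2(COC(=O)[C@@H](OC)c3ccccc3)ON=C(c3ccc(OCc4ccccc4)c(OC)c3)[C@H]2CO[Si](C)(C)C(C)(C)C)ccc1OCc1ccccc1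
F3 | step 9 | open-chain keto diol (aryl ketone, tertiary and primary OH, silyl ether intact) | COc1cc(C[C@@](O)(CO)[C@H](CO[Si](C)(C)C(C)(C)C)C(=O)c2ccc(OCc3ccccc3)c(OC)c2)ccc1OCc1ccccc1
F4 | step 9 | open-chain keto α-hydroxy acid (silyl ether intact) | COc1cc(C[C@@](O)(C(=O)O)[C@H](CO[Si](C)(C)C(C)(C)C)C(=O)c2ccc(OCc3ccccc3)c(OC)c2)ccc1OCc1ccccc1
F5 | step 8 | fused isoxazoline lactol (anomeric mixture) | COc1cc(C[C@]23ON=C(c4ccc(OCc5ccccc5)c(OC)c4)[C@H]2COC3O)ccc1OCc1ccccc1
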